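Compound numbers 1–46 are fixed by the steps below and are used in every section.

## Analysis of the target

Nakijiquinone E (46) joins two rearranged drimane (avarane) sesquiterpene units through an anilino-quinone C–N bond. Each unit is a trans-decalin (ring A: C1–C5 and C10; ring B: C5–C10) with four stereocentres: the quaternary C5 (methyl), C8 (CH–CH3), the quaternary C9 (methyl and the CH2 link C11) and the ring-fusion C10–H. Both units have the same configuration, 5β-methyl, 10α-H, 9β-methyl, 9α-CH2 and 8β-methyl, that is (1R,2S,4aS,8aS) in naphthalene numbering, and the methyl groups on C5 and C9 are 1,3-diaxial. Unit A has the C4 exo-methylene group and is bound through C11 to a benzene ring with one free C–H (C1′ CH2, C2′ OH, C3′ NH, C4′ OH, C5′ CO2Me). Unit B has the C3,C4 ring alkene and is bound to a 2-hydroxy-1,4-benzoquinone that carries the nitrogen on C5. The sensitive groups are the exo-methylene group (acid moves it into the ring), the oxidisable aminoresorcinol, the aminohydroxyquinone and the methyl ester. The main difficulty is the pair of decalins: C9 is quaternary, lies between the stereocentres C8 and C10, and the hydrocarbon skeleton offers no handle to direct reagents. The strategy rests on a pattern in ring B of unit A: C9 sits beside C8, which can be a ketone, and is bonded to C10–H, which is bonded to the quaternary C5, which is bonded to C4 with its exocyclic CH2. A C9 radical between a ketone and an ester that adds to C10 of a C5=C10 alkene, followed by addition of the C5 radical to C4 of an alkyne, leaves exactly this pattern, and the ring alkene of unit B is the isomerised form of the same exo-methylene decalin.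

## Retrosynthetic reasoning

**C–N bond between the halves.** 46 is cut at the bond between the aniline nitrogen and quinone C5, giving amine 28 and methoxyquinone 45. This is the only bond between the two units, and it forms by addition–elimination without acid or strong base, so the most sensitive array is made last. The forward step needs attack by nitrogen at the one remaining vinylogous ester carbon of 45.

**Quinone of unit B.** 45 goes back to dimethoxyquinone 44 (one C–OMe changed to C–OH) and 44 to tetramethoxyarene 43 (oxidative demethylation). Storing the quinone as four methyl ethers lets the arene survive hydride, organomagnesium, hot base and radical steps. 43 is the alkene isomer of 42: the exo-methylene group is moved to C3=C4. This direction is downhill, so both units can be built with one decalin construction.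

**Arene of unit A.** 28 goes back to azo compound 27 (N=N cleavage), 27 to resorcylate 26 (C3′–N bond by azo coupling at the only activated free position), 26 to bis-ether 25, 25 to bromide 24 (C5′–C bond by carbonylation), and 24 to 23 (C5′–Br). Neither an ester nor a nitrogen function would survive the reductions on the decalin, so 23 carries only acetal-protected phenols and the two substituents are added afterwards, each at the site the oxygens direct to.

**C9 methyl group.** In 23 and 42 the C9 methyl group is the former ester carbon: aldehydes 21 and 40 (carbonyl to CH3), alcohols 20 and 39, esters 19 and 38. The ester was needed to generate the radical; reducing it to CH3 also releases auxiliary 6 for re-use.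

**C8 methyl group.** 19 and 38 go back to oxalates 18 and 37, carbinols 17 and 36, and ketones 16 and 35: the C8–CH3 bond comes from methyl addition to the ketone, and the C8–O bond is removed by a radical reaction. Hydrogenation of a C8 alkene is not an option, because the C4 exo-methylene group would be reduced first. The oxygen is removed before the ester is reduced, so that a β-hydroxy aldehyde, which would undergo retro-aldol cleavage in hot base, never appears.

**Both rings.** 16 is cut at C9–C10 and C4–C5 to give the acyclic enyne keto ester 15; 35 goes back to 34 in the same way. This removes both rings and the stereocentres C5, C9 and C10 in one step and leaves a chain that can be assembled by enolate chemistry. The forward reaction must form the C9 radical, close ring B 6-endo on the alkene, close ring A 6-exo on the alkyne and end by hydrogen transfer to the vinyl radical, with the auxiliary choosing the face at C9.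

**C9–C11 bond.** 15 and 34 come from the common keto ester 10 and benzylic bromides 14 and 33 by alkylation at the carbon between the two carbonyl groups. Branching at 10 keeps everything before it common to both units.

**Chain and small fragments.** 10 is cut between the ketone-side CH2 and the allylic CH2 into acetoacetate 8 (from 6 and 7) and allylic bromide 5. 5 comes from 1 through 2, 3 and 4, with the (E)-alkene set by an olefination. 14 comes from 11 through 12 and 13, and 33 from 29 through 31 and 32.

## Alternatives that were turned down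

**Alternative 1:** The unit B decalin A1 (the same compound as 43) is disconnected at its methyl and hydrogen positions, not at ring bonds. It would arise by backbone rearrangement of the drim-8(12)-ene A2, which carries the tetramethoxyphenylmethyl group on C9 and would be made from the chiral-pool lactone sclareolide A3. In the forward step a strong Lewis acid gives the C8 cation of A2; H9, the C10 methyl group, H5 and the axial C4 methyl group then shift one after another, each on the face where it already sits, and a proton leaves C3.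
- For it: A3 is cheap and enantiopure, so the absolute configuration is secure. All four stereocentres are relayed, and A1 would be reached in fewer steps than 43 is here. On these points it is stronger than the chosen strategy for unit B.
- Against it: proton loss gives the more stable ring alkene, so only unit B is served. Unit A needs the less stable exo-methylene isomer, which cannot be reached from A1 by equilibration, so a second, different construction would be needed. The cation cascade can also stop early or be trapped by the electron-rich arene.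
- Comparison: the chosen strategy makes the exo-methylene decalin by ring closure and reaches the ring alkene from it (42 to 43), so one construction serves both halves.

**Alternative 2:** The benzoate ring of unit A is disconnected at the arene bonds C3–C4 and C1–C6. Phthalimide A4 would form in one flask from the 1,3-bis(silyloxy)diene A5, which carries the phthalimido group on its terminal carbon, and the acid chloride A6, a 3-methoxyacryloyl chloride with the unit A decalinylmethyl group on its α-carbon. The terminal carbon of A5 is acylated by A6; base then makes the central carbon add to the methoxymethylene carbon, methanol is lost and the ring aromatises.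
- For it: all substituents of the arene are placed by construction, the nitrogen arrives protected, and no electrophile is used near the exo-methylene group. On regiocontrol of the arene it is stronger than steps 18–22, which rely on directing effects.
- Against it: it leaves the decalin, the hard part, unsolved, since A6 presupposes the finished unit A skeleton with a three-carbon acyl chain on the neopentyl C11. Acylation at the hindered, nitrogen-bearing terminus of A5 competes with O-acylation and with reaction at the other terminus. A4 still needs hydrazinolysis beside a methyl ester. Unit B is not addressed.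
- Comparison: the chosen strategy takes the arene from commercial 11, adds its two substituents in five steps, and puts the main effort into the decalin stereocentres.

**Alternative 3:** The C9–CH3 and C10–H bonds of unit A are disconnected. Oxasilolane A7 would arise from the (bromomethyl)dimethylsilyl ether A8 of a 9-arylmethyl octalin-8β-ol with a C9=C10 alkene and a ketal at C4. A tin hydride chain generates the silylmethyl radical, which closes 5-exo on C9 from the β face held by the C8 oxygen, and the C10 radical takes hydrogen on the α face. Later steps would cleave the C–Si bond to give the methyl group, turn the C8 oxygen into a methyl group and turn the ketal into the exo-methylene group.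
- For it: 5-exo closures of silicon tethers are very reliable, C9 is fixed relative to C8 by the tether, the octalin comes from an enantiopure building block of known configuration, and the C8 methyl group could be set by hydrogenation before any exo-methylene group exists. On those points it is stronger than steps 11 and 14.
- Against it: the radical must bond to a fully substituted alkene carbon that already bears the arylmethyl group, the trans fusion depends on the face of hydrogen transfer to C10, and the step makes one C–C bond and no ring. Three separate functional-group sequences follow it, and unit B would need a second pass.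
- Comparison: the chosen strategy closes both rings and sets C5, C9 and C10 in one step from an open chain, with the exo-methylene group formed directly, at the price of concentrating the risk in that step.

Key step: step 11

Abbreviations used in names:
- Phm = (1S,2R,5S)-5-methyl-2-(2-phenylpropan-2-yl)cyclohexyl, the ester group of (+)-8-phenylmenthol 6.
- DecA = (1R,2S,4aS,8aS)-1,2,4a-trimethyl-5-methylidenedecahydronaphthalen-1-yl.
- DecB = (1R,2S,4aS,8aS)-1,2,4a,5-tetramethyl-1,2,3,4,4a,7,8,8a-octahydronaphthalen-1-yl.
- Decalin intermediates are named with avarane numbering; all are trans-fused with 10α-H, and β is the face of the C5 methyl group.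
- Arene positions of unit A are primed (C1′ bears C11).

Remark on the chemistry: the (+)-auxiliary 6 is assumed to lead to the (5S,10S) series, by analogy with aryl-terminated closures of the same ester class; if the sense proves opposite, the enantiomer of 6 is used and nothing else changes.

Remark on the chemistry: carbinols 17 and 36 may form as mixtures at C8; the epimer from attack on the α face is drawn, and both epimers give the same C8 radical in steps 14 and 30.

## Route

Step 1
Reactants: 1 hex-5-yn-1-ol
Product: 2 hex-5-ynal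
Conditions: TEMPO (cat.), PhI(OAc)2, CH2Cl2, rt; used as a solution
Reagents that add atoms: none
Why: Nitroxyl-catalysed oxidation of a primary alcohol stops at the aldehyde and does not touch the terminal alkyne; the volatile aldehyde is not concentrated.

Step 2
Reactants: 2 hex-5-ynal
Product: 3 ethyl (E)-2-methyloct-2-en-7-ynoate
Conditions: Ph3P=C(CH3)CO2Et, CH2Cl2, rt
Reagents that add atoms: ethyl 2-(triphenyl-λ5-phosphanylidene)propanoate, CCOC(=O)C(C)=P(c1ccccc1)(c1ccccc1)c1ccccc1
Why: Wittig reaction of a stabilised, α-branched ylide gives the (E)-trisubstituted alkene, the geometry that later places H10 axial and anti to the C9 ester.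

Step 3
Reactants: 3 ethyl (E)-2-methyloct-2-en-7-ynoate
Product: 4 (E)-2-methyloct-2-en-7-yn-1-ol
Conditions: i-Bu2AlH, CH2Cl2, −78 °C; aq. potassium sodium tartrate
Reagents that add atoms: none
Why: 1,2-Reduction of an enoate by an aluminium hydride gives the allylic alcohol with the alkene geometry unchanged.

Step 4
Reactants: 4 (E)-2-methyloct-2-en-7-yn-1-ol
Product: 5 (E)-8-bromo-7-methyloct-6-en-1-yne
Conditions: CBr4, PPh3, CH2Cl2, 0 °C
Reagents that add atoms: tetrabromomethane, BrC(Br)(Br)Br
Why: Appel reaction; the neutral conditions convert the primary allylic alcohol without allylic transposition or loss of geometry.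

Step 5
Reactants: 6 (+)-8-phenylmenthol; 7 2,2,6-trimethyl-4H-1,3-dioxin-4-one
Product: 8 Phm 3-oxobutanoate
Conditions: xylene, 140 °C, acetone distilled off
Reagents that add atoms: none
Why: Thermolysis of the dioxinone releases acetylketene, which the hindered secondary alcohol traps (acetoacetylation).

Step 6
Reactants: 8 Phm 3-oxobutanoate; 5 (E)-8-bromo-7-methyloct-6-en-1-yne
Product: 10 Phm (E)-6-methyl-3-oxododec-6-en-11-ynoate, via dianion 9 (not isolated)
Conditions: NaH, THF, 0 °C; n-BuLi, −10 °C; then 5, −10 → 0 °C; aq. NH4Cl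
Reagents that add atoms: none
Why: γ-Alkylation of an acetoacetate dianion: the terminal carbanion is the more nucleophilic site and displaces the primary allylic bromide by SN2. Such dianions are alkylated by halides that carry a free terminal alkyne.

Step 7
Reactants: 11 2,4-dihydroxybenzaldehyde
Product: 12 2,4-bis(methoxymethoxy)benzaldehyde
Conditions: MOMCl, i-Pr2NEt, CH2Cl2, 0 → 40 °C
Reagents that add atoms: chloromethyl methyl ether, COCCl
Why: O-Alkylation of both phenols by an α-chloro ether. The acetals survive base, hydride, organomagnesium and hot alkali and can later be removed without protic acid.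

Step 8
Reactants: 12 2,4-bis(methoxymethoxy)benzaldehyde
Product: 13 [2,4-bis(methoxymethoxy)phenyl]methanol
Conditions: NaBH4, MeOH, 0 °C
Reagents that add atoms: none
Why: Borohydride reduction of an aryl aldehyde.

Step 9
Reactants: 13 [2,4-bis(methoxymethoxy)phenyl]methanol
Product: 14 1-(bromomethyl)-2,4-bis(methoxymethoxy)benzene
Conditions: CBr4, PPh3, CH2Cl2, −10 °C; used at once
Reagents that add atoms: tetrabromomethane, BrC(Br)(Br)Br
Why: Appel reaction under neutral conditions; the electron-rich benzylic bromide ionises easily and is therefore used cold and without storage.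

Step 10
Reactants: 10 Phm (E)-6-methyl-3-oxododec-6-en-11-ynoate; 14 1-(bromomethyl)-2,4-bis(methoxymethoxy)benzene
Product: 15 Phm (E)-2-[2,4-bis(methoxymethoxy)benzyl]-6-methyl-3-oxododec-6-en-11-ynoate (both C2 epimers)
Conditions: K2CO3, acetone, 0 °C → rt
Reagents that add atoms: none
Why: C-Alkylation of a β-keto ester enolate by a reactive benzylic bromide; one equivalent of bromide limits dialkylation. The C2 configuration is irrelevant because C2 becomes the radical centre.

Step 11
Reactants: 15 Phm (E)-2-[2,4-bis(methoxymethoxy)benzyl]-6-methyl-3-oxododec-6-en-11-ynoate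
Product: 16 Phm 9α-[2,4-bis(methoxymethoxy)benzyl]-5β-methyl-4-methylidene-8-oxo-trans-decalin-9β-carboxylate
Conditions: Mn(OAc)3·2H2O (2.2 equiv), Yb(OTf)3 (1 equiv), CF3CH2OH/EtOH 9:1, argon, −5 → 0 °C
Reagents that add atoms: none
Why: Yb(OTf)3 binds the dicarbonyl unit of 15 and speeds its enolisation, and Mn(OAc)3 (trivalent manganese) oxidises the enolate by one electron to the electrophilic tertiary radical at C9. This radical adds 6-endo-trig to C10, the less substituted end of the (E)-C5=C10 alkene, through a chair, which closes ring B, forms C9–C10 and leaves a tertiary radical at C5. The C5 radical adds 6-exo-dig to the inner alkyne carbon C4, closing ring A and forming C4–C5, and the vinyl radical takes a hydrogen atom from ethanol to give the exo-methylene group. The closest known reaction type is the Mn(OAc)3-mediated oxidative polycyclisation of unsaturated β-keto esters to trans-decalins, including lanthanide-triflate-assisted closures of 8-phenylmenthyl esters and closures that end on alkynes. At C9 the phenyl group of the auxiliary covers one face of the radical, so the alkene adds to the other (absolute sense); the ester ends axial (β) and the larger arylmethyl group equatorial, as in closures of α-alkyl β-keto esters. At C10 the (E)-alkene places H10 axial and anti to the ester; at C5 the second closure makes the new bond equatorial on ring B, so the methyl group is axial (β) and the fusion trans. The step needs 6-endo over 5-exo attack on the alkene (a tertiary radical results), 6-exo over 7-endo attack on the alkyne (ring size), and closure of the C5 radical faster than its oxidation (no copper salt, low concentration of dissolved oxidant). The arene cannot trap the C5 radical because its free ortho position is meta to both ether groups, and the product cannot be oxidised again because C9 is quaternary.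

Step 12
Reactants: 16 Phm 9α-[2,4-bis(methoxymethoxy)benzyl]-5β-methyl-4-methylidene-8-oxo-trans-decalin-9β-carboxylate
Product: 17 Phm 9α-[2,4-bis(methoxymethoxy)benzyl]-8β-hydroxy-5β,8α-dimethyl-4-methylidene-trans-decalin-9β-carboxylate
Conditions: MeMgBr, CeCl3, THF, −78 → −20 °C; aq. NH4Cl at −20 °C
Reagents that add atoms: methylmagnesium bromide, C[Mg]Br
Why: Cerium-modified Grignard addition to a hindered, enolisable ketone; the neopentyl ester is not attacked. Attack is expected on the α face, away from the axial ester, and the cold quench prevents retro-aldol opening of the alkoxide.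

Step 13
Reactants: 17 Phm 9α-[2,4-bis(methoxymethoxy)benzyl]-8β-hydroxy-5β,8α-dimethyl-4-methylidene-trans-decalin-9β-carboxylate
Product: 18 Phm 9α-[2,4-bis(methoxymethoxy)benzyl]-8β-[(methoxyoxalyl)oxy]-5β,8α-dimethyl-4-methylidene-trans-decalin-9β-carboxylate
Conditions: ClC(O)CO2Me, Et3N, DMAP, CH2Cl2, 0 °C → rt
Reagents that add atoms: methyl chlorooxoacetate, COC(=O)C(=O)Cl
Why: Acylation of a tertiary alcohol by a very electrophilic acid chloride with nucleophilic catalysis. The oxalate is the radical precursor for removing the C8 oxygen before C9 carries an aldehyde.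

Step 14
Reactants: 18 Phm 9α-[2,4-bis(methoxymethoxy)benzyl]-8β-[(methoxyoxalyl)oxy]-5β,8α-dimethyl-4-methylidene-trans-decalin-9β-carboxylate
Product: 19 Phm 9α-[2,4-bis(methoxymethoxy)benzyl]-5β,8β-dimethyl-4-methylidene-trans-decalin-9β-carboxylate
Conditions: Bu3SnH, AIBN, toluene, 110 °C
Reagents that add atoms: none
Why: Barton-type radical deoxygenation of a tertiary methyl oxalate: the stannyl radical adds to the oxalate and the C8–O bond breaks to the tertiary C8 radical. The stannane should deliver hydrogen axially on the α face, opposite the axial C9 ester, which makes the C8 methyl group equatorial (β), as tertiary cyclohexyl radicals generally take hydrogen axially. The C4 alkene is too remote to be reached by the C8 radical.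

Step 15
Reactants: 19 Phm 9α-[2,4-bis(methoxymethoxy)benzyl]-5β,8β-dimethyl-4-methylidene-trans-decalin-9β-carboxylate
Product: 20 {9α-[2,4-bis(methoxymethoxy)benzyl]-5β,8β-dimethyl-4-methylidene-trans-decalin-9β-yl}methanol
Conditions: LiAlH4, THF, reflux
Reagents that add atoms: none
Why: Hydride reduction of the hindered ester to the neopentyl alcohol; nothing else in 19 is reducible, and alcohol 6 is released for recovery.

Step 16
Reactants: 20 {9α-[2,4-bis(methoxymethoxy)benzyl]-5β,8β-dimethyl-4-methylidene-trans-decalin-9β-yl}methanol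
Product: 21 9α-[2,4-bis(methoxymethoxy)benzyl]-5β,8β-dimethyl-4-methylidene-trans-decalin-9β-carbaldehyde
Conditions: Dess–Martin periodinane, NaHCO3, CH2Cl2, rt
Reagents that add atoms: none
Why: Buffered hypervalent-iodine oxidation of a primary alcohol; the aldehyde has no α-hydrogen and cannot epimerise.

Step 17
Reactants: 21 9α-[2,4-bis(methoxymethoxy)benzyl]-5β,8β-dimethyl-4-methylidene-trans-decalin-9β-carbaldehyde
Product: 23 1-(DecA-methyl)-2,4-bis(methoxymethoxy)benzene, via hydrazone 22 (not isolated)
Conditions: N2H4·H2O, KOH, diethylene glycol, 130 °C, then 210 °C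
Reagents that add atoms: none
Why: Wolff–Kishner reduction (Huang-Minlon procedure), the standard way to turn an aldehyde on a quaternary carbon into a methyl group. Aryl acetals and the isolated alkene are stable to hot alkali, and no β-hydroxyl group is left to trigger retro-aldol cleavage.

Step 18
Reactants: 23 1-(DecA-methyl)-2,4-bis(methoxymethoxy)benzene
Product: 24 1-bromo-5-(DecA-methyl)-2,4-bis(methoxymethoxy)benzene
Conditions: NBS, MeCN, −20 → 0 °C, dark
Reagents that add atoms: N-bromosuccinimide, O=C1CCC(=O)N1Br
Why: Electrophilic aromatic bromination: C5′ is para to the C2′ ether and ortho to the C4′ ether, and it is less hindered than C3′ between the ethers. In a dry, non-nucleophilic medium the resorcinol diether ring should react faster than the 1,1-disubstituted alkene.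

Step 19
Reactants: 24 1-bromo-5-(DecA-methyl)-2,4-bis(methoxymethoxy)benzene
Product: 25 methyl 5-(DecA-methyl)-2,4-bis(methoxymethoxy)benzoate
Conditions: Pd(OAc)2 (cat.), Xantphos (cat.), CO (1 atm), Et3N, MeOH, 70 °C
Reagents that add atoms: carbon monoxide, [C-]#[O+]; methanol, CO
Why: Palladium-catalysed alkoxycarbonylation of an aryl bromide (oxidative addition, CO insertion, methanolysis); under CO the hindered alkene does not compete for the arylpalladium intermediate.

Step 20
Reactants: 25 methyl 5-(DecA-methyl)-2,4-bis(methoxymethoxy)benzoate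
Product: 26 methyl 5-(DecA-methyl)-2,4-dihydroxybenzoate
Conditions: ZnBr2, n-PrSH, CH2Cl2, 0 °C
Reagents that add atoms: none
Why: The Lewis acid activates each acetal and the thiol takes over the methoxymethyl group. No protic acid is present, so the exo-methylene group should not migrate.

Step 21
Reactants: 26 methyl 5-(DecA-methyl)-2,4-dihydroxybenzoate
Product: 27 methyl 3-[(E)-(4-bromophenyl)diazenyl]-5-(DecA-methyl)-2,4-dihydroxybenzoate
Conditions: 4-BrC6H4N2BF4, pyridine, THF, 0 °C
Reagents that add atoms: 4-bromobenzenediazonium tetrafluoroborate, Brc1ccc([N+]#N)cc1.F[B-](F)(F)F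
Why: Azo coupling: C3′ between the two hydroxyl groups is the only free position they activate (C6′ is meta to both). Arenediazonium ions do not attack isolated alkenes.

Step 22
Reactants: 27 methyl 3-[(E)-(4-bromophenyl)diazenyl]-5-(DecA-methyl)-2,4-dihydroxybenzoate
Product: 28 methyl 3-amino-5-(DecA-methyl)-2,4-dihydroxybenzoate
Conditions: Na2S2O4, THF/H2O, 50 °C, argon; used at once
Reagents that add atoms: none
Why: Dithionite cleaves the N=N bond reductively to the aniline and 4-bromoaniline without touching ester or alkene. The aminoresorcinol is air-sensitive and is carried forward directly.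

Step 23
Reactants: 29 1,2,4,5-tetramethoxybenzene
Product: 31 2,3,5,6-tetramethoxybenzaldehyde, via aryllithium 30 (not isolated)
Conditions: n-BuLi, TMEDA, THF, 0 °C; then DMF; aq. NH4Cl
Reagents that add atoms: N,N-dimethylformamide, CN(C)C=O
Why: Directed ortho-lithiation (each ring C–H lies beside a methoxy group) followed by formylation.

Step 24
Reactants: 31 2,3,5,6-tetramethoxybenzaldehyde
Product: 32 (2,3,5,6-tetramethoxyphenyl)methanol
Conditions: NaBH4, MeOH, 0 °C
Reagents that add atoms: none
Why: Borohydride reduction of an aryl aldehyde.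

Step 25
Reactants: 32 (2,3,5,6-tetramethoxyphenyl)methanol
Product: 33 3-(bromomethyl)-1,2,4,5-tetramethoxybenzene
Conditions: PBr3, CH2Cl2, 0 °C
Reagents that add atoms: phosphorus tribromide, BrP(Br)Br
Why: Conversion of a benzylic alcohol to the bromide; the methyl ethers tolerate the reagent and this bromide can be stored.

Step 26
Reactants: 10 Phm (E)-6-methyl-3-oxododec-6-en-11-ynoate; 33 3-(bromomethyl)-1,2,4,5-tetramethoxybenzene
Product: 34 Phm (E)-6-methyl-3-oxo-2-(2,3,5,6-tetramethoxybenzyl)dodec-6-en-11-ynoate (both C2 epimers)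
Conditions: K2CO3, acetone, 40 °C
Reagents that add atoms: none
Why: C-Alkylation of the β-keto ester enolate, as in step 10.

Step 27
Reactants: 34 Phm (E)-6-methyl-3-oxo-2-(2,3,5,6-tetramethoxybenzyl)dodec-6-en-11-ynoate
Product: 35 Phm 5β-methyl-4-methylidene-8-oxo-9α-(2,3,5,6-tetramethoxybenzyl)-trans-decalin-9β-carboxylate
Conditions: Mn(OAc)3·2H2O (2.2 equiv), Yb(OTf)3 (1 equiv), CF3CH2OH/EtOH 9:1, argon, −5 → 0 °C
Reagents that add atoms: none
Why: The same oxidative radical bicyclisation as step 11 (6-endo-trig, then 6-exo-dig, then hydrogen transfer), with the same control elements. Both ortho positions of this arene are substituted, so it cannot trap the C5 radical, and its twisted methoxy groups make it a poor electron donor toward Mn(OAc)3 at 0 °C.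

Step 28
Reactants: 35 Phm 5β-methyl-4-methylidene-8-oxo-9α-(2,3,5,6-tetramethoxybenzyl)-trans-decalin-9β-carboxylate
Product: 36 Phm 8β-hydroxy-5β,8α-dimethyl-4-methylidene-9α-(2,3,5,6-tetramethoxybenzyl)-trans-decalin-9β-carboxylate
Conditions: MeMgBr, CeCl3, THF, −78 → −20 °C; aq. NH4Cl at −20 °C
Reagents that add atoms: methylmagnesium bromide, C[Mg]Br
Why: Cerium-modified Grignard addition to the hindered ketone, as in step 12.

Step 29
Reactants: 36 Phm 8β-hydroxy-5β,8α-dimethyl-4-methylidene-9α-(2,3,5,6-tetramethoxybenzyl)-trans-decalin-9β-carboxylate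
Product: 37 Phm 8β-[(methoxyoxalyl)oxy]-5β,8α-dimethyl-4-methylidene-9α-(2,3,5,6-tetramethoxybenzyl)-trans-decalin-9β-carboxylate
Conditions: ClC(O)CO2Me, Et3N, DMAP, CH2Cl2, 0 °C → rt
Reagents that add atoms: methyl chlorooxoacetate, COC(=O)C(=O)Cl
Why: Acylation of the tertiary alcohol, as in step 13.

Step 30
Reactants: 37 Phm 8β-[(methoxyoxalyl)oxy]-5β,8α-dimethyl-4-methylidene-9α-(2,3,5,6-tetramethoxybenzyl)-trans-decalin-9β-carboxylate
Product: 38 Phm 5β,8β-dimethyl-4-methylidene-9α-(2,3,5,6-tetramethoxybenzyl)-trans-decalin-9β-carboxylate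
Conditions: Bu3SnH, AIBN, toluene, 110 °C
Reagents that add atoms: none
Why: Barton-type radical deoxygenation of the tertiary oxalate with axial hydrogen delivery on the α face, as in step 14, giving the 8β-methyl group.

Step 31
Reactants: 38 Phm 5β,8β-dimethyl-4-methylidene-9α-(2,3,5,6-tetramethoxybenzyl)-trans-decalin-9β-carboxylate
Product: 39 [5β,8β-dimethyl-4-methylidene-9α-(2,3,5,6-tetramethoxybenzyl)-trans-decalin-9β-yl]methanol
Conditions: LiAlH4, THF, reflux
Reagents that add atoms: none
Why: Hydride reduction of the hindered ester, as in step 15, with release of 6.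

Step 32
Reactants: 39 [5β,8β-dimethyl-4-methylidene-9α-(2,3,5,6-tetramethoxybenzyl)-trans-decalin-9β-yl]methanol
Product: 40 5β,8β-dimethyl-4-methylidene-9α-(2,3,5,6-tetramethoxybenzyl)-trans-decalin-9β-carbaldehyde
Conditions: Dess–Martin periodinane, NaHCO3, CH2Cl2, rt
Reagents that add atoms: none
Why: Oxidation of the neopentyl alcohol, as in step 16; the buffered reagent does not attack the electron-rich arene.

Step 33
Reactants: 40 5β,8β-dimethyl-4-methylidene-9α-(2,3,5,6-tetramethoxybenzyl)-trans-decalin-9β-carbaldehyde
Product: 42 3-(DecA-methyl)-1,2,4,5-tetramethoxybenzene, via hydrazone 41 (not isolated)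
Conditions: N2H4·H2O, KOH, diethylene glycol, 130 °C, then 210 °C
Reagents that add atoms: none
Why: Wolff–Kishner reduction, as in step 17; aryl methyl ethers are stable to these conditions.

Step 34
Reactants: 42 3-(DecA-methyl)-1,2,4,5-tetramethoxybenzene
Product: 43 3-(DecB-methyl)-1,2,4,5-tetramethoxybenzene
Conditions: RhCl3·3H2O (cat.), EtOH, 80 °C
Reagents that add atoms: none
Why: Rhodium hydride addition and elimination move the exocyclic alkene to the more stable trisubstituted C3=C4 position. Migration cannot pass the quaternary C5, and no stereocentre is touched.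

Step 35
Reactants: 43 3-(DecB-methyl)-1,2,4,5-tetramethoxybenzene
Product: 44 3-(DecB-methyl)-2,5-dimethoxy-1,4-benzoquinone
Conditions: (NH4)2Ce(NO3)6, MeCN/H2O, 0 °C
Reagents that add atoms: water, O
Why: Oxidative demethylation: the arene radical cation is attacked by water at a para pair of methoxy-bearing carbons and two molecules of methanol leave. The trisubstituted alkene tolerates the short exposure at 0 °C.

Step 36
Reactants: 44 3-(DecB-methyl)-2,5-dimethoxy-1,4-benzoquinone
Product: 45 3-(DecB-methyl)-2-hydroxy-5-methoxy-1,4-benzoquinone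
Conditions: KOH, MeOH/H2O, 0 °C → rt; then aq. HCl to pH 3
Reagents that add atoms: water, O
Why: Addition–elimination at a vinylogous ester. The methoxy group beside the decalinylmethyl group is twisted out of the quinone plane, donates less and so sits on the more electrophilic carbon; it is replaced first, and the resulting anion resists a second hydrolysis.

Step 37
Reactants: 28 methyl 3-amino-5-(DecA-methyl)-2,4-dihydroxybenzoate; 45 3-(DecB-methyl)-2-hydroxy-5-methoxy-1,4-benzoquinone
Product: 46 nakijiquinone E
Conditions: EtOH (degassed), 50 °C, argon, dark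
Reagents that add atoms: none
Why: Addition–elimination of the aniline nitrogen at C5 of the quinone, the only vinylogous ester carbon left, with loss of methanol. The product is a vinylogous amide, which deactivates the quinone toward a second addition, and the neutral medium spares the exo-methylene group and the ester. No stereocentre is formed or touched.

## Compound list

1 | hex-5-yn-1-ol | C#CCCCCO | starting material
2 | hex-5-ynal | C#CCCCC=O | intermediate
3 | ethyl (E)-2-methyloct-2-en-7-ynoate | CCOC(=O)/C(C)=C/CCCC#C | intermediate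
4 | (E)-2-methyloct-2-en-7-yn-1-ol | OC/C(C)=C/CCCC#C | intermediate
5 | (E)-8-bromo-7-methyloct-6-en-1-yne | BrC/C(C)=C/CCCC#C | intermediate
6 | (+)-8-phenylmenthol, (1S,2R,5S)-5-methyl-2-(2-phenylpropan-2-yl)cyclohexan-1-ol | CC(C)(c1ccccc1)[C@H]1CC[C@H](C)C[C@@H]1O | starting material
7 | 2,2,6-trimethyl-4H-1,3-dioxin-4-one | CC1=CC(=O)OC(C)(C)O1 | starting material
8 | Phm 3-oxobutanoate | CC(=O)CC(=O)O[C@H]1C[C@@H](C)CC[C@@H]1C(C)(C)c1ccccc1 | intermediate
9 | sodium lithium dienolate (dianion) of 8 | [Na+].[Li+].C=C([O-])C=C([O-])O[C@H]1C[C@@H](C)CC[C@@H]1C(C)(C)c1ccccc1 | intermediate (not isolated)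
10 | Phm (E)-6-methyl-3-oxododec-6-en-11-ynoate | O=C(CC(=O)CC/C(C)=C/CCCC#C)O[C@H]1C[C@@H](C)CC[C@@H]1C(C)(C)c1ccccc1 | intermediate
11 | 2,4-dihydroxybenzaldehyde | O=Cc1ccc(O)cc1O | starting material
12 | 2,4-bis(methoxymethoxy)benzaldehyde | O=Cc1ccc(OCOC)cc1OCOC | intermediate
13 | [2,4-bis(methoxymethoxy)phenyl]methanol | OCc1ccc(OCOC)cc1OCOC | intermediate
14 | 1-(bromomethyl)-2,4-bis(methoxymethoxy)benzene | BrCc1ccc(OCOC)cc1OCOC | intermediate
15 | Phm (E)-2-[2,4-bis(methoxymethoxy)benzyl]-6-methyl-3-oxododec-6-en-11-ynoate (C2 epimers) | O=C(C(Cc1ccc(OCOC)cc1OCOC)C(=O)CC/C(C)=C/CCCC#C)O[C@H]1C[C@@H](C)CC[C@@H]1C(C)(C)c1ccccc1 | intermediate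
16 | Phm 9α-[2,4-bis(methoxymethoxy)benzyl]-5β-methyl-4-methylidene-8-oxo-trans-decalin-9β-carboxylate | C=C1CCC[C@H]2[C@](C(=O)O[C@H]3C[C@@H](C)CC[C@@H]3C(C)(C)c3ccccc3)(Cc3ccc(OCOC)cc3OCOC)C(=O)CC[C@]12C | intermediate
17 | Phm 9α-[2,4-bis(methoxymethoxy)benzyl]-8β-hydroxy-5β,8α-dimethyl-4-methylidene-trans-decalin-9β-carboxylate | C=C1CCC[C@H]2[C@](C(=O)O[C@H]3C[C@@H](C)CC[C@@H]3C(C)(C)c3ccccc3)(Cc3ccc(OCOC)cc3OCOC)[C@@](C)(O)CC[C@]12C | intermediate
18 | Phm 9α-[2,4-bis(methoxymethoxy)benzyl]-8β-[(methoxyoxalyl)oxy]-5β,8α-dimethyl-4-methylidene-trans-decalin-9β-carboxylate | C=C1CCC[C@H]2[C@](C(=O)O[C@H]3C[C@@H](C)CC[C@@H]3C(C)(C)c3ccccc3)(Cc3ccc(OCOC)cc3OCOC)[C@@](C)(OC(=O)C(=O)OC)CC[C@]12C | intermediate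
19 | Phm 9α-[2,4-bis(methoxymethoxy)benzyl]-5β,8β-dimethyl-4-methylidene-trans-decalin-9β-carboxylate | C=C1CCC[C@H]2[C@](C(=O)O[C@H]3C[C@@H](C)CC[C@@H]3C(C)(C)c3ccccc3)(Cc3ccc(OCOC)cc3OCOC)[C@@H](C)CC[C@]12C | intermediate
20 | {9α-[2,4-bis(methoxymethoxy)benzyl]-5β,8β-dimethyl-4-methylidene-trans-decalin-9β-yl}methanol | C=C1CCC[C@H]2[C@](CO)(Cc3ccc(OCOC)cc3OCOC)[C@@H](C)CC[C@]12C | intermediate
21 | 9α-[2,4-bis(methoxymethoxy)benzyl]-5β,8β-dimethyl-4-methylidene-trans-decalin-9β-carbaldehyde | C=C1CCC[C@H]2[C@](C=O)(Cc3ccc(OCOC)cc3OCOC)[C@@H](C)CC[C@]12C | intermediate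
22 | hydrazone of 21 | C=C1CCC[C@H]2[C@](C=NN)(Cc3ccc(OCOC)cc3OCOC)[C@@H](C)CC[C@]12C | intermediate (not isolated)
23 | 1-(DecA-methyl)-2,4-bis(methoxymethoxy)benzene | C=C1CCC[C@H]2[C@](C)(Cc3ccc(OCOC)cc3OCOC)[C@@H](C)CC[C@]12C | intermediate
24 | 1-bromo-5-(DecA-methyl)-2,4-bis(methoxymethoxy)benzene | C=C1CCC[C@H]2[C@](C)(Cc3cc(Br)c(OCOC)cc3OCOC)[C@@H](C)CC[C@]12C | intermediate
25 | methyl 5-(DecA-methyl)-2,4-bis(methoxymethoxy)benzoate | C=C1CCC[C@H]2[C@](C)(Cc3cc(C(=O)OC)c(OCOC)cc3OCOC)[C@@H](C)CC[C@]12C | intermediate
26 | methyl 5-(DecA-methyl)-2,4-dihydroxybenzoate | C=C1CCC[C@H]2[C@](C)(Cc3cc(C(=O)OC)c(O)cc3O)[C@@H](C)CC[C@]12C | intermediate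
27 | methyl 3-[(E)-(4-bromophenyl)diazenyl]-5-(DecA-methyl)-2,4-dihydroxybenzoate | C=C1CCC[C@H]2[C@](C)(Cc3cc(C(=O)OC)c(O)c(/N=N/c4ccc(Br)cc4)c3O)[C@@H](C)CC[C@]12C | intermediate
28 | methyl 3-amino-5-(DecA-methyl)-2,4-dihydroxybenzoate | C=C1CCC[C@H]2[C@](C)(Cc3cc(C(=O)OC)c(O)c(N)c3O)[C@@H](C)CC[C@]12C | intermediate
29 | 1,2,4,5-tetramethoxybenzene | COc1cc(OC)c(OC)cc1OC | starting material
30 | (2,3,5,6-tetramethoxyphenyl)lithium | [Li]c1c(OC)c(OC)cc(OC)c1OC | intermediate (not isolated)
31 | 2,3,5,6-tetramethoxybenzaldehyde | O=Cc1c(OC)c(OC)cc(OC)c1OC | intermediate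
32 | (2,3,5,6-tetramethoxyphenyl)methanol | OCc1c(OC)c(OC)cc(OC)c1OC | intermediate
33 | 3-(bromomethyl)-1,2,4,5-tetramethoxybenzene | BrCc1c(OC)c(OC)cc(OC)c1OC | intermediate
34 | Phm (E)-6-methyl-3-oxo-2-(2,3,5,6-tetramethoxybenzyl)dodec-6-en-11-ynoate (C2 epimers) | O=C(C(Cc1c(OC)c(OC)cc(OC)c1OC)C(=O)CC/C(C)=C/CCCC#C)O[C@H]1C[C@@H](C)CC[C@@H]1C(C)(C)c1ccccc1 | intermediate
35 | Phm 5β-methyl-4-methylidene-8-oxo-9α-(2,3,5,6-tetramethoxybenzyl)-trans-decalin-9β-carboxylate | C=C1CCC[C@H]2[C@](C(=O)O[C@H]3C[C@@H](C)CC[C@@H]3C(C)(C)c3ccccc3)(Cc3c(OC)c(OC)cc(OC)c3OC)C(=O)CC[C@]12C | intermediate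
36 | Phm 8β-hydroxy-5β,8α-dimethyl-4-methylidene-9α-(2,3,5,6-tetramethoxybenzyl)-trans-decalin-9β-carboxylate | C=C1CCC[C@H]2[C@](C(=O)O[C@H]3C[C@@H](C)CC[C@@H]3C(C)(C)c3ccccc3)(Cc3c(OC)c(OC)cc(OC)c3OC)[C@@](C)(O)CC[C@]12C | intermediate
37 | Phm 8β-[(methoxyoxalyl)oxy]-5β,8α-dimethyl-4-methylidene-9α-(2,3,5,6-tetramethoxybenzyl)-trans-decalin-9β-carboxylate | C=C1CCC[C@H]2[C@](C(=O)O[C@H]3C[C@@H](C)CC[C@@H]3C(C)(C)c3ccccc3)(Cc3c(OC)c(OC)cc(OC)c3OC)[C@@](C)(OC(=O)C(=O)OC)CC[C@]12C | intermediate
38 | Phm 5β,8β-dimethyl-4-methylidene-9α-(2,3,5,6-tetramethoxybenzyl)-trans-decalin-9β-carboxylate | C=C1CCC[C@H]2[C@](C(=O)O[C@H]3C[C@@H](C)CC[C@@H]3C(C)(C)c3ccccc3)(Cc3c(OC)c(OC)cc(OC)c3OC)[C@@H](C)CC[C@]12C | intermediate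
39 | [5β,8β-dimethyl-4-methylidene-9α-(2,3,5,6-tetramethoxybenzyl)-trans-decalin-9β-yl]methanol | C=C1CCC[C@H]2[C@](CO)(Cc3c(OC)c(OC)cc(OC)c3OC)[C@@H](C)CC[C@]12C | intermediate
40 | 5β,8β-dimethyl-4-methylidene-9α-(2,3,5,6-tetramethoxybenzyl)-trans-decalin-9β-carbaldehyde | C=C1CCC[C@H]2[C@](C=O)(Cc3c(OC)c(OC)cc(OC)c3OC)[C@@H](C)CC[C@]12C | intermediate
41 | hydrazone of 40 | C=C1CCC[C@H]2[C@](C=NN)(Cc3c(OC)c(OC)cc(OC)c3OC)[C@@H](C)CC[C@]12C | intermediate (not isolated)
42 | 3-(DecA-methyl)-1,2,4,5-tetramethoxybenzene | C=C1CCC[C@H]2[C@](C)(Cc3c(OC)c(OC)cc(OC)c3OC)[C@@H](C)CC[C@]12C | intermediate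
43 | 3-(DecB-methyl)-1,2,4,5-tetramethoxybenzene | COc1cc(OC)c(OC)c(C[C@]2(C)[C@@H](C)CC[C@]3(C)C(C)=CCC[C@@H]23)c1OC | intermediate
44 | 3-(DecB-methyl)-2,5-dimethoxy-1,4-benzoquinone | COC1=CC(=O)C(OC)=C(C[C@]2(C)[C@@H](C)CC[C@]3(C)C(C)=CCC[C@@H]23)C1=O | intermediate
45 | 3-(DecB-methyl)-2-hydroxy-5-methoxy-1,4-benzoquinone (the C3=C4 isomer of ilimaquinone) | COC1=CC(=O)C(O)=C(C[C@]2(C)[C@@H](C)CC[C@]3(C)C(C)=CCC[C@@H]23)C1=O | intermediate
46 | nakijiquinone E, methyl 5-(DecA-methyl)-3-{[5-(DecB-methyl)-4-hydroxy-3,6-dioxocyclohexa-1,4-dien-1-yl]amino}-2,4-dihydroxybenzoate | C=C1CCC[C@H]2[C@](C)(Cc3cc(C(=O)OC)c(O)c(NC4=CC(=O)C(O)=C(C[C@]5(C)[C@@H](C)CC[C@]6(C)C(C)=CCC[C@@H]56)C4=O)c3O)[C@@H](C)CC[C@]12C | target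

## Step count and least certain steps

Total: 37 steps. Longest linear sequence: 19 steps (1 → 2 → 3 → 4 → 5 → 10 → 15 → 16 → 17 → 18 → 19 → 20 → 21 → 23 → 24 → 25 → 26 → 27 → 28 → 46).

**Step 11 (key step).** The tertiary C5 radical may be oxidised by the manganese salt to the cation before it reaches the alkyne, which would end in elimination instead of ring A. The alkyne may be attacked 7-endo, the second closure may give some cis fusion, and a radical held as a tight two-point chelate would place the ester beside the ketone oxygen and leave it equatorial, which inverts C9 relative to C10. The face selectivity of the auxiliary is also unproven for an α-substituted substrate. Fallback: 15 is deprotonated (NaH, THF, 0 °C) and the enolate brominated with N-bromosuccinimide at −78 °C to give Phm (E)-2-[2,4-bis(methoxymethoxy)benzyl]-2-bromo-6-methyl-3-oxododec-6-en-11-ynoate F1. Slow addition of (Me3Si)3SiH with AIBN in benzene at 80 °C then generates the same C9 radical with no oxidant and no chelating salt. The C5 radical can then only cyclise or be reduced, the vinyl radical is reduced by the silane, and the route is rejoined at 16.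

**Step 27 (repeat of the closure in the tetramethoxy series).** Besides the risks of step 11, the very electron-rich arene may be oxidised by electron transfer to the manganese salt. Fallback: 34 is brominated in the same way to Phm (E)-2-bromo-6-methyl-3-oxo-2-(2,3,5,6-tetramethoxybenzyl)dodec-6-en-11-ynoate F2, which is cyclised with (Me3Si)3SiH and AIBN and rejoins the route at 35.

**Step 14 (step 30 is the same reaction in the other series and is not treated separately).** Hydrogen transfer to the C8 radical on the β face would give the 8α-methyl epimer, and the selectivity between the two faces may be modest. Fallback from 16, using hydrogenation with the C4 alkene masked: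
- Epoxidation of the only alkene (m-chloroperbenzoic acid, NaHCO3, CH2Cl2, 0 °C) gives the 4,4-spiro-epoxide of 16, Phm 9α-[2,4-bis(methoxymethoxy)benzyl]-4,4-(epoxymethano)-5β-methyl-8-oxo-trans-decalin-9β-carboxylate F3.
- Methylenation of the hindered ketone with Cp2TiMe2 (toluene, 70 °C) gives the 8-methylidene compound F4.
- Hydrogenation (H2, Pd/C, EtOAc) adds hydrogen from the α face, away from the axial ester, to give the 8β-methyl epoxide F5.
- Deoxygenation of the epoxide (MeReO3 cat., PPh3, toluene, 60 °C) restores the exo-methylene group and rejoins the route at 19.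

**Step 18.** Electrophilic bromine may add to or substitute at the exo-methylene group in competition with the arene. Fallback from 23, placing the carboxyl carbon without an electrophilic halogen:
- The acetals are removed first (ZnBr2, n-PrSH, CH2Cl2, 0 °C) to give 4-(DecA-methyl)benzene-1,3-diol F6.
- Ortho-carboxylation of the resorcinol with MeOMgOCO2Me (magnesium methyl carbonate) in DMF at 120 °C gives 5-(DecA-methyl)-2,4-dihydroxybenzoic acid F7, with attack expected at the less hindered position para to the second hydroxyl group.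
- Esterification with trimethylsilyldiazomethane in MeOH/toluene rejoins the route at 26.

**Step 37.** The aniline is flanked by two hydroxyl groups and is a weak nucleophile, so the substitution may be slow. This leaves time for oxidation of the aminoresorcinol by the quinone or by air, and for attack through oxygen followed by ring closure to a phenoxazinone. Fallback from 27, with the phenols protected during the union:
- Alkylation of both hydroxyl groups (NaH, MOMCl, DMF, 0 °C) gives methyl 3-[(E)-(4-bromophenyl)diazenyl]-5-(DecA-methyl)-2,4-bis(methoxymethoxy)benzoate F8.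
- Reduction with Na2S2O4 gives methyl 3-amino-5-(DecA-methyl)-2,4-bis(methoxymethoxy)benzoate F9, which has nitrogen as its only nucleophile and cannot be oxidised to a quinone imine.
- Reaction of F9 with 45 in EtOH at 60 °C gives the bis(methoxymethyl) ether of nakijiquinone E, F10.
- Removal of the acetals on silica-supported NaHSO4 in CH2Cl2 at rt gives 46.

## Further compounds

F1 | step 11 | Phm (E)-2-[2,4-bis(methoxymethoxy)benzyl]-2-bromo-6-methyl-3-oxododec-6-en-11-ynoate | O=C(C(Br)(Cc1ccc(OCOC)cc1OCOC)C(=O)CC/C(C)=C/CCCC#C)O[C@H]1C[C@@H](C)CC[C@@H]1C(C)(C)c1ccccc1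
F2 | step 27 | Phm (E)-2-bromo-6-methyl-3-oxo-2-(2,3,5,6-tetramethoxybenzyl)dodec-6-en-11-ynoate | O=C(C(Br)(Cc1c(OC)c(OC)cc(OC)c1OC)C(=O)CC/C(C)=C/CCCC#C)O[C@H]1C[C@@H](C)CC[C@@H]1C(C)(C)c1ccccc1
F3 | step 14 | Phm 9α-[2,4-bis(methoxymethoxy)benzyl]-4,4-(epoxymethano)-5β-methyl-8-oxo-trans-decalin-9β-carboxylate (C4 epimers) | C1OC12CCC[C@H]3[C@](C(=O)O[C@H]4C[C@@H](C)CC[C@@H]4C(C)(C)c4ccccc4)(Cc4ccc(OCOC)cc4OCOC)C(=O)CC[C@]23C
F4 | step 14 | Phm 9α-[2,4-bis(methoxymethoxy)benzyl]-4,4-(epoxymethano)-5β-methyl-8-methylidene-trans-decalin-9β-carboxylate (C4 epimers) | C1OC12CCC[C@H]3[C@](C(=O)O[C@H]4C[C@@H](C)CC[C@@H]4C(C)(C)c4ccccc4)(Cc4ccc(OCOC)cc4OCOC)C(=C)CC[C@]23C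
F5 | step 14 | Phm 9α-[2,4-bis(methoxymethoxy)benzyl]-4,4-(epoxymethano)-5β,8β-dimethyl-trans-decalin-9β-carboxylate (C4 epimers) | C1OC12CCC[C@H]3[C@](C(=O)O[C@H]4C[C@@H](C)CC[C@@H]4C(C)(C)c4ccccc4)(Cc4ccc(OCOC)cc4OCOC)[C@@H](C)CC[C@]23C
F6 | step 18 | 4-(DecA-methyl)benzene-1,3-diol | C=C1CCC[C@H]2[C@](C)(Cc3ccc(O)cc3O)[C@@H](C)CC[C@]12C
F7 | step 18 | 5-(DecA-methyl)-2,4-dihydroxybenzoic acid | C=C1CCC[C@H]2[C@](C)(Cc3cc(C(=O)O)c(O)cc3O)[C@@H](C)CC[C@]12C
F8 | step 37 | methyl 3-[(E)-(4-bromophenyl)diazenyl]-5-(DecA-methyl)-2,4-bis(methoxymethoxy)benzoate | C=C1CCC[C@H]2[C@](C)(Cc3cc(C(=O)OC)c(OCOC)c(/N=N/c4ccc(Br)cc4)c3OCOC)[C@@H](C)CC[C@]12C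
F9 | step 37 | methyl 3-amino-5-(DecA-methyl)-2,4-bis(methoxymethoxy)benzoate | C=C1CCC[C@H]2[C@](C)(Cc3cc(C(=O)OC)c(OCOC)c(N)c3OCOC)[C@@H](C)CC[C@]12C
F10 | step 37 | bis(methoxymethyl) ether of nakijiquinone E | C=C1CCC[C@H]2[C@](C)(Cc3cc(C(=O)OC)c(OCOC)c(NC4=CC(=O)C(O)=C(C[C@]5(C)[C@@H](C)CC[C@]6(C)C(C)=CCC[C@@H]56)C4=O)c3OCOC)[C@@H](C)CC[C@]12C
A1 | alternative 1 | 3-(DecB-methyl)-1,2,4,5-tetramethoxybenzene (same compound as 43) | COc1cc(OC)c(OC)c(C[C@]2(C)[C@@H](C)CC[C@]3(C)C(C)=CCC[C@@H]23)c1OC
A2 | alternative 1 | 11-(2,3,5,6-tetramethoxyphenyl)drim-8(12)-ene | C=C1CC[C@H]2C(C)(C)CCC[C@]2(C)[C@H]1Cc1c(OC)c(OC)cc(OC)c1OC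
A3 | alternative 1 | (+)-sclareolide | CC1(C)CCC[C@@]2(C)[C@H]1CC[C@@]3(C)OC(=O)C[C@H]23
A4 | alternative 2 | methyl 5-(DecA-methyl)-2,4-dihydroxy-3-phthalimidobenzoate | C=C1CCC[C@H]2[C@](C)(Cc3cc(C(=O)OC)c(O)c(N4C(=O)c5ccccc5C4=O)c3O)[C@@H](C)CC[C@]12C
A5 | alternative 2 | 2-[4-methoxy-2,4-bis(trimethylsilyloxy)buta-1,3-dien-1-yl]isoindoline-1,3-dione | COC(O[Si](C)(C)C)=CC(O[Si](C)(C)C)=CN1C(=O)c2ccccc2C1=O
A6 | alternative 2 | 2-(DecA-methyl)-3-methoxyacryloyl chloride | C=C1CCC[C@H]2[C@](C)(CC(=COC)C(Cl)=O)[C@@H](C)CC[C@]12C
A7 | alternative 3 | trans-decalin fused to the 2,2-dimethyl-1,2-oxasilolane at C8 and C9, with the 9α-[2,4-bis(methoxymethoxy)benzyl] group and the C4 ethylene ketal | C[Si]1(C)C[C@@]2(Cc4ccc(OCOC)cc4OCOC)[C@@H](O1)CC[C@@]3(C)[C@H]2CCCC35OCCO5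
A8 | alternative 3 | (bromomethyl)dimethylsilyl ether of the 9-[2,4-bis(methoxymethoxy)benzyl]-5β-methyl-Δ9(10)-octalin-8β-ol C4 ethylene ketal | BrC[Si](C)(C)O[C@H]1CC[C@@]2(C)C(CCCC23OCCO3)=C1Cc1ccc(OCOC)cc1OCOC
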